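**Retrosynthetic overview**

1. Target ⇐ allylic oxidation of a C5 isopropenyl group to the C15 enal, after two acylations (O6 angelate, O9 methacrylate) of a 6α,9α-dihydroxy α-methylene lactone.
2. Lactone (second ring, formed last) ⇐ carbonylative lactonisation of a cis 7-ethynyl/8-hydroxy pair; 6-OH and 9-OH ⇐ one 8-OH-directed double reduction of a 6,9-dione.
3. Quaternary C10 ⇐ 1,2-vinyl shift from C9 to C10 (vinylogous semipinacol) started by ionising a C6 dimethyl ketal; C8–O ⇐ SN2 inversion of an 8-bromide that first steers the vinyl addition.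
4. 9-Vinyl carbinol ⇐ vinyl 1,2-addition to a cyclohexenone carrying the C5 isopropenyl and C7 alkynyl groups, both installed by conjugate additions to a quinone monoketal.
5. Carbocycle (first ring) ⇐ oxidative dearomatisation of o-cresol, whose methyl group becomes C14.

Convention: positions are given in elemane numbering (C1–C15 of the target); β is the ring face that carries the C7–C11 bond, α the opposite face; the SMILES strings define absolute configuration.
Assumption: the target is exactly the stereoisomer of the given SMILES (in this convention 5α side chain, 6α-angelate, 9α-methacrylate, 12,8β-olide, 10β-vinyl), and all starting materials named below are purchasable.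

**Step 1**
Reactants: 1 o-cresol
Product: 3 4,4-dimethoxy-2-methylcyclohexa-2,5-dien-1-one, via 4-methoxy-2-methylphenol 2 (not isolated)
Conditions: PhI(OAc)2 (2.2 equiv), MeOH, 0 °C to rt
Reagents that add atoms: methanol, CO
Why: Oxidative dearomatisation of a para-unsubstituted phenol by a trivalent iodine oxidant (para-methoxylation to 2, then a second oxidation in methanol) gives the quinone monoketal; no stereocentre is formed.

**Step 2**
Reactants: 3 quinone monoketal; 4 ethynyltrimethylsilane
Product: 6 (5R)-4,4-dimethoxy-2-methyl-5-[(trimethylsilyl)ethynyl]cyclohex-2-en-1-one, via alkynylalane 5 (not isolated)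
Conditions: 4, n-BuLi, t-BuOMe, −40 °C; Me2AlCl, 0 °C; then 3, Ni(acac)2 (5 mol%), Ph-bis(oxazoline) ligand (6 mol%), 0 °C; aq. NH4Cl
Reagents that add atoms: dimethylaluminium chloride, C[Al](C)Cl (its AlMe2 group is carried in 5 only)
Why: Nickel-catalysed asymmetric conjugate alkynylation (1,4-addition of an alkynylalane) goes to the unsubstituted, more electrophilic enone arm, and the chiral bis(oxazoline)–nickel catalyst (ligand enantiomer chosen for 5R) sets C7 with the alkynyl group on the β face.

**Step 3**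
Reactants: 6 alkynyl enone; 7 isopropenylmagnesium bromide
Product: 9 (5R)-4,4-dimethoxy-2-methyl-3-(prop-1-en-2-yl)-5-[(trimethylsilyl)ethynyl]cyclohex-2-en-1-one, via silyl enol ether 8 (not isolated)
Conditions: 7, CuBr·SMe2 (10 mol%), Me3SiCl, THF, −78 °C; then Pd(OAc)2 (10 mol%), O2 (1 atm), DMSO, 25 °C
Reagents that add atoms: chlorotrimethylsilane, C[Si](C)(C)Cl (its Me3Si group is carried in 8 only)
Why: Copper-catalysed 1,4-addition of the alkenyl Grignard reagent to the remaining α-methyl enone with silyl trapping, then Saegusa–Ito dehydrosilylation, re-forms the C10=C5 enone now bearing the isopropenyl group; the transient C5 centre is erased and C7, the ketal and the silyl alkyne are untouched.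

**Step 4**
Reactants: 9 isopropenyl dienone
Product: 10 (5R,6S)-6-bromo-4,4-dimethoxy-2-methyl-3-(prop-1-en-2-yl)-5-[(trimethylsilyl)ethynyl]cyclohex-2-en-1-one
Conditions: LiN(SiMe3)2, THF, −78 °C; then NBS, −78 °C
Reagents that add atoms: N-bromosuccinimide, BrN1C(=O)CCC1=O
Why: Kinetic α'-enolisation (C8–H is the only enolisable position) and electrophilic bromination of the lithium enolate; NBS approaches anti to the neighbouring C7 alkynyl group and gives the trans 8α-bromide.

**Step 5**
Reactants: 10 bromo dienone; 11 vinylmagnesium bromide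
Product: 12 (1R,5R,6S)-6-bromo-4,4-dimethoxy-2-methyl-3-(prop-1-en-2-yl)-5-[(trimethylsilyl)ethynyl]-1-vinylcyclohex-2-en-1-ol
Conditions: 11, LaCl3·2LiCl, THF, −78 °C; aq. NH4Cl at −78 °C
Reagents that add atoms: none
Why: Lanthanum-promoted Grignard 1,2-addition (enolisation and 1,4-addition suppressed) occurs anti to the C–Br bond (polar Felkin–Anh/Cornforth control, the rod-like C7 alkynyl group offering little opposition), so vinyl enters on the β face and the 9-OH is α, cis to bromine, which rules out epoxide closure.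

**Step 6**
Reactants: 12 vinyl carbinol ketal
Product: 13 (2S,5R,6S)-6-bromo-4-methoxy-2-methyl-3-(prop-1-en-2-yl)-5-[(trimethylsilyl)ethynyl]-2-vinylcyclohex-3-en-1-one
Conditions: Me3SiOTf (10 mol%), 4 Å MS, CH2Cl2, −78 to −40 °C; Et3N quench
Reagents that add atoms: none
Why: Proposed new method: ketal-ionisation-triggered vinylogous semipinacol rearrangement, in which catalytic Me3SiOTf ionises the C6 dimethyl ketal to an alkoxy-allyl cation with positive charge shared by C6 and the methyl-bearing C10, the vinyl group on the adjacent carbinol C9 (pushed by the hydroxyl lone pair) migrates suprafacially to C10, C9 collapses to the ketone and C6 remains as a methyl enol ether, so the β-vinyl configuration of C9 is transferred to the new quaternary C10 (vinyl β, methyl α), vinyl migrating in preference to the bromine-bearing C8 (no ring contraction); the closest known reaction types are the acid-promoted quinol–enedione (dienone–phenol type) 1,2-shift and Lewis-acid semipinacol rearrangements of allylic alcohols, neither shown as a ketal-triggered vinyl shift that creates an all-carbon quaternary stereocentre.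

**Step 7**
Reactants: 13 rearranged bromo ketone
Product: 15 (2S,5S,6R)-5-ethynyl-6-hydroxy-4-methoxy-2-methyl-3-(prop-1-en-2-yl)-2-vinylcyclohex-3-en-1-one, via formate ester 14 (not isolated)
Conditions: HCO2K, MeOH, 40 °C; then K2CO3 (cat.), 0 °C
Reagents that add atoms: potassium formate, [K+].[O-]C=O
Why: SN2 displacement of the α-keto bromide by formate with inversion (8α-Br to 8β-O), then methanolysis of the formate and protodesilylation of the alkyne in the same pot, gives the 8β-hydroxy ketone cis to the 7β-ethynyl group.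

**Step 8**
Reactants: 15 hydroxy ketone enol ether
Product: 17 3-ethynyl-6-methyl-5-(prop-1-en-2-yl)-6-vinylcyclohexane-1,2,4-triol (6α,8β,9α-triol), via hydroxy dione 16 (not isolated)
Conditions: (CO2H)2 (cat.), THF–H2O, 0 °C; then Me4NBH(OAc)3 (5 equiv), MeCN–AcOH, −30 °C
Reagents that add atoms: water, O
Why: Mild-acid hydrolysis of the dienol ether with kinetic axial protonation at C5 keeps the isopropenyl group out of conjugation and places it equatorial (5α), and the Evans–Saksena hydroxyl-directed reduction then delivers hydride from boron bound to the 8β-OH to the β faces of C9 (1,2-anti) and C6 (1,3-anti), setting 9α-OH and 6α-OH.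

**Step 9**
Reactants: 17 triol
Product: 18 6α,9α-dihydroxyelema-1,3,11(13)-trien-12,8β-olide
Conditions: PdCl2 (5 mol%), SnCl2 (5 mol%), PPh3 (10 mol%), CO (8 atm), MeCN, 75 °C
Reagents that add atoms: carbon monoxide, [C-]#[O+]
Why: Palladium-catalysed cyclocarbonylation of a homopropargylic alcohol (alkoxycarbonyl-palladium addition across the alkyne, then protonolysis) closes the α-methylene-γ-butyrolactone with retention at C7 and C8; only the 8β-OH is gauche to the 7β-ethynyl group, the 6α-OH being trans-diaxial to it in the preferred chair.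

**Step 10**
Reactants: 18 diol lactone; 19 methacryloyl chloride
Product: 20 6α-hydroxy-9α-methacryloyloxyelema-1,3,11(13)-trien-12,8β-olide
Conditions: 19 (1.1 equiv), Et3N, DMAP (cat.), CH2Cl2, −40 °C
Reagents that add atoms: none
Why: Site-selective acylation (nucleophilic catalysis): the equatorial 9α-OH reacts while the 6α-OH is axial and 1,3-diaxial to the C10 methyl group; no stereocentre is touched.

**Step 11**
Reactants: 20 mono-methacrylate; 21 angelic acid
Product: 23 6α-angeloyloxy-9α-methacryloyloxyelema-1,3,11(13)-trien-12,8β-olide, via mixed anhydride 22 (not isolated)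
Conditions: 21, 2,4,6-Cl3C6H2COCl, Et3N, toluene, 0 °C; then 20, DMAP, toluene, 60 °C
Reagents that add atoms: 2,4,6-trichlorobenzoyl chloride, O=C(Cl)c1c(Cl)cc(Cl)cc1Cl (its acyl group is carried in 22 only)
Why: Yamaguchi esterification through the mixed anhydride acylates the hindered axial 6α-OH with retention at C6 under conditions that keep the (Z)-geometry of the angelate.

**Step 12**
Reactants: 23 diester
Product: 24 6α-angeloyloxy-9α-methacryloyloxy-15-oxoelema-1,3,11(13)-trien-12,8β-olide (target)
Conditions: SeO2 (1.1 equiv), 1,4-dioxane, 60 °C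
Reagents that add atoms: selenium dioxide, O=[Se]=O
Why: Selenium dioxide allylic oxidation (ene reaction, 2,3-shift, further oxidation to the enal) attacks the methyl group of the only electron-rich 1,1-disubstituted alkene; the vinyl group has no allylic hydrogen, the three acrylate-type alkenes are electron-poor, and no stereocentre is affected.

**Compound list**

1 | o-cresol (2-methylphenol) | Cc1ccccc1O | starting material
2 | 4-methoxy-2-methylphenol | Cc1cc(OC)ccc1O | intermediate
3 | 4,4-dimethoxy-2-methylcyclohexa-2,5-dien-1-one | CC1=CC(OC)(OC)C=CC1=O | intermediate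
4 | ethynyltrimethylsilane | C#C[Si](C)(C)C | starting material
5 | dimethyl[(trimethylsilyl)ethynyl]aluminium | C[Al](C)C#C[Si](C)(C)C | intermediate
6 | (5R)-4,4-dimethoxy-2-methyl-5-[(trimethylsilyl)ethynyl]cyclohex-2-en-1-one (alkynyl at C7, β) | CC1=CC(OC)(OC)[C@@H](C#C[Si](C)(C)C)CC1=O | intermediate
7 | isopropenylmagnesium bromide (prop-1-en-2-ylmagnesium bromide) | CC(=C)[Mg]Br | starting material
8 | {[4,4-dimethoxy-2-methyl-3-(prop-1-en-2-yl)-5-[(trimethylsilyl)ethynyl]cyclohex-1-en-1-yl]oxy}trimethylsilane (3,5-trans, 5R) | CC1=C(O[Si](C)(C)C)C[C@H](C#C[Si](C)(C)C)C(OC)(OC)[C@H]1C(C)=C | intermediate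
9 | (5R)-4,4-dimethoxy-2-methyl-3-(prop-1-en-2-yl)-5-[(trimethylsilyl)ethynyl]cyclohex-2-en-1-one | CC1=C(C(C)=C)C(OC)(OC)[C@@H](C#C[Si](C)(C)C)CC1=O | intermediate
10 | (5R,6S)-6-bromo-4,4-dimethoxy-2-methyl-3-(prop-1-en-2-yl)-5-[(trimethylsilyl)ethynyl]cyclohex-2-en-1-one (8α-Br, trans to alkynyl) | CC1=C(C(C)=C)C(OC)(OC)[C@@H](C#C[Si](C)(C)C)[C@H](Br)C1=O | intermediate
11 | vinylmagnesium bromide | C=C[Mg]Br | starting material
12 | (1R,5R,6S)-6-bromo-4,4-dimethoxy-2-methyl-3-(prop-1-en-2-yl)-5-[(trimethylsilyl)ethynyl]-1-vinylcyclohex-2-en-1-ol (9β-vinyl, 9α-OH) | CC1=C(C(C)=C)C(OC)(OC)[C@@H](C#C[Si](C)(C)C)[C@H](Br)[C@@]1(O)C=C | intermediate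
13 | (2S,5R,6S)-6-bromo-4-methoxy-2-methyl-3-(prop-1-en-2-yl)-5-[(trimethylsilyl)ethynyl]-2-vinylcyclohex-3-en-1-one (10β-vinyl, 10α-methyl) | C=C[C@@]1(C)C(C(C)=C)=C(OC)[C@@H](C#C[Si](C)(C)C)[C@H](Br)C1=O | intermediate
14 | formate ester of the 8β-alcohol: 4-methoxy-6-methyl-2-oxo-5-(prop-1-en-2-yl)-3-[(trimethylsilyl)ethynyl]-6-vinylcyclohex-4-en-1-yl formate (8β-O, 7β-alkynyl, 10β-vinyl) | C=C[C@@]1(C)C(C(C)=C)=C(OC)[C@@H](C#C[Si](C)(C)C)[C@@H](OC=O)C1=O | intermediate
15 | (2S,5S,6R)-5-ethynyl-6-hydroxy-4-methoxy-2-methyl-3-(prop-1-en-2-yl)-2-vinylcyclohex-3-en-1-one (8β-OH) | C=C[C@@]1(C)C(C(C)=C)=C(OC)[C@@H](C#C)[C@@H](O)C1=O | intermediate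
16 | 5-ethynyl-6-hydroxy-2-methyl-3-(prop-1-en-2-yl)-2-vinylcyclohexane-1,4-dione (5α-isopropenyl, 7β-ethynyl, 8β-OH, 10β-vinyl) | C=C[C@@]1(C)[C@H](C(C)=C)C(=O)[C@@H](C#C)[C@@H](O)C1=O | intermediate
17 | 3-ethynyl-6-methyl-5-(prop-1-en-2-yl)-6-vinylcyclohexane-1,2,4-triol (6α-OH, 8β-OH, 9α-OH, 7β-ethynyl, 5α-isopropenyl, 10β-vinyl) | C=C[C@@]1(C)[C@H](C(C)=C)[C@H](O)[C@@H](C#C)[C@@H](O)[C@@H]1O | intermediate
18 | 6α,9α-dihydroxyelema-1,3,11(13)-trien-12,8β-olide (5βH,7αH,8αH,10α-methyl) | C=C[C@@]1(C)[C@H](C(C)=C)[C@H](O)[C@H]2C(=C)C(=O)O[C@H]2[C@@H]1O | intermediate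
19 | methacryloyl chloride | CC(=C)C(Cl)=O | starting material
20 | 6α-hydroxy-9α-methacryloyloxyelema-1,3,11(13)-trien-12,8β-olide | C=C[C@@]1(C)[C@H](C(C)=C)[C@H](O)[C@H]2C(=C)C(=O)O[C@H]2[C@@H]1OC(=O)C(=C)C | intermediate
21 | angelic acid ((Z)-2-methylbut-2-enoic acid) | C/C=C(/C)C(=O)O | starting material
22 | (Z)-2-methylbut-2-enoic 2,4,6-trichlorobenzoic anhydride | C/C=C(/C)C(=O)OC(=O)c1c(Cl)cc(Cl)cc1Cl | intermediate
23 | 6α-angeloyloxy-9α-methacryloyloxyelema-1,3,11(13)-trien-12,8β-olide | C=C[C@@]1(C)[C@H](C(C)=C)[C@H](OC(=O)/C(C)=C\C)[C@H]2C(=C)C(=O)O[C@H]2[C@@H]1OC(=O)C(=C)C | intermediate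
24 | 6α-angeloyloxy-9α-methacryloyloxy-15-oxoelema-1,3,11(13)-trien-12,8β-olide (CNP0102441.1) | C=C[C@@]1(C)[C@H](C(=C)C=O)[C@H](OC(=O)/C(C)=C\C)[C@H]2C(=C)C(=O)O[C@H]2[C@@H]1OC(=O)C(=C)C | target

**Totals**

Total step count: 12. Longest linear sequence: 12 steps (from o-cresol 1).

**Three steps most likely to fail**

Step 6 (the proposed 1,2-vinyl shift). The risks are ionisation of the tertiary carbinol or plain ketal-to-enol-ether elimination instead of migration. The fallback uses known chemistry and builds the quaternary centre by enolate C–C bond formation instead of a shift. It sets out from 6: copper-catalysed conjugate addition of 7 (CuBr·SMe2, THF, −78 °C) occurs trans to the C7 alkynyl group, and the magnesium enolate is captured in the same flask by acetaldehyde, anti to the new C5 substituent, to give the aldol adduct 2-(1-hydroxyethyl)-4,4-dimethoxy-2-methyl-3-(prop-1-en-2-yl)-5-[(trimethylsilyl)ethynyl]cyclohexan-1-one F3 (hydroxyethyl β, methyl α, isopropenyl α). Burgess dehydration towards the methyl group gives the 10β-vinyl ketone 4,4-dimethoxy-2-methyl-3-(prop-1-en-2-yl)-5-[(trimethylsilyl)ethynyl]-2-vinylcyclohexan-1-one F4. LiN(SiMe3)2 then NBS gives its 8α-bromide F5. HCO2K in MeOH gives the 8β-formate F6, which on methanolysis and desilylation with catalytic K2CO3 gives the 8β-hydroxy ketone dimethyl ketal F7. Aqueous acid hydrolysis of the ketal of F7 gives dione 16, where the fallback comes back to the route for the reduction of step 8.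

Step 2 (asymmetric conjugate alkynylation next to the ketal carbon). The risks are low rate or low enantioselectivity. The fallback replaces catalyst control by auxiliary control. It sets out from 3: transketalisation with (1R,2R)-1,2-diphenylethane-1,2-diol (pyridinium tosylate, benzene, reflux) gives the chiral spiroketal (2R,3R)-7-methyl-2,3-diphenyl-1,4-dioxaspiro[4.5]deca-6,9-dien-8-one F1. Addition of alane 5 with Ni(acac)2 and no chiral ligand occurs anti to the nearer phenyl group and gives the alkynylated spiroketal F2 (the antipodal diol is used if the induction is opposite). Acid-catalysed exchange with methanol (camphorsulfonic acid) releases the diol and gives 6, where the fallback comes back to the route.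

Step 12 (late allylic oxidation). The risks are competing attack at C5–H, incomplete oxidation, or angelate isomerisation. The fallback uses photooxygenation instead of selenium chemistry. It sets out from 23: a singlet-oxygen ene reaction (O2, visible light, tetraphenylporphyrin, CH2Cl2, −20 °C) on the isopropenyl group gives the primary allylic hydroperoxide 15-hydroperoxy-6α-angeloyloxy-9α-methacryloyloxyelema-1,3,11(13)-trien-12,8β-olide F8. Ac2O and pyridine (Kornblum–DeLaMare-type dehydration) convert F8 into 24, where the fallback comes back to the route.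

**Further compounds**

F1 | step 2 | (2R,3R)-7-methyl-2,3-diphenyl-1,4-dioxaspiro[4.5]deca-6,9-dien-8-one | CC1=CC2(O[C@H](c3ccccc3)[C@@H](c3ccccc3)O2)C=CC1=O
F2 | step 2 | (2R,3R,10R)-7-methyl-2,3-diphenyl-10-[(trimethylsilyl)ethynyl]-1,4-dioxaspiro[4.5]dec-6-en-8-one | CC1=CC2(O[C@H](c3ccccc3)[C@@H](c3ccccc3)O2)[C@@H](C#C[Si](C)(C)C)CC1=O
F3 | step 6 | 2-(1-hydroxyethyl)-4,4-dimethoxy-2-methyl-3-(prop-1-en-2-yl)-5-[(trimethylsilyl)ethynyl]cyclohexan-1-one (hydroxyethyl β, methyl α, isopropenyl α, alkynyl β; carbinol centre unassigned) | CC(O)[C@@]1(C)[C@H](C(C)=C)C(OC)(OC)[C@@H](C#C[Si](C)(C)C)CC1=O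
F4 | step 6 | 4,4-dimethoxy-2-methyl-3-(prop-1-en-2-yl)-5-[(trimethylsilyl)ethynyl]-2-vinylcyclohexan-1-one (10β-vinyl, 5α-isopropenyl, 7β-alkynyl) | C=C[C@@]1(C)[C@H](C(C)=C)C(OC)(OC)[C@@H](C#C[Si](C)(C)C)CC1=O
F5 | step 6 | 6-bromo-4,4-dimethoxy-2-methyl-3-(prop-1-en-2-yl)-5-[(trimethylsilyl)ethynyl]-2-vinylcyclohexan-1-one (8α-Br) | C=C[C@@]1(C)[C@H](C(C)=C)C(OC)(OC)[C@@H](C#C[Si](C)(C)C)[C@H](Br)C1=O
F6 | step 6 | 3,3-dimethoxy-5-methyl-6-oxo-4-(prop-1-en-2-yl)-2-[(trimethylsilyl)ethynyl]-5-vinylcyclohexyl formate (8β-formate) | C=C[C@@]1(C)[C@H](C(C)=C)C(OC)(OC)[C@@H](C#C[Si](C)(C)C)[C@@H](OC=O)C1=O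
F7 | step 6 | 5-ethynyl-6-hydroxy-4,4-dimethoxy-2-methyl-3-(prop-1-en-2-yl)-2-vinylcyclohexan-1-one (8β-OH) | C=C[C@@]1(C)[C@H](C(C)=C)C(OC)(OC)[C@@H](C#C)[C@@H](O)C1=O
F8 | step 12 | 15-hydroperoxy-6α-angeloyloxy-9α-methacryloyloxyelema-1,3,11(13)-trien-12,8β-olide | C=C[C@@]1(C)[C@H](C(=C)COO)[C@H](OC(=O)/C(C)=C\C)[C@H]2C(=C)C(=O)O[C@H]2[C@@H]1OC(=O)C(=C)C
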